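## Retrosynthetic overview

1. The target ⇐ its bis-MOM ether (one acid step at the end); the primary CH2OH ⇐ a vinyl group (oxidative cleavage, then reduction).
2. Key C1–C2 disconnection: diaryl ether benzaldehyde + a (Z)-γ-(MOM-oxy)allyl–B(Ipc)2 reagent. The metalated allyl ether acts as an α-alkoxy carbanion (d1), so two normally electrophilic carbons are joined and both stereocentres are set in that step.
3. Diaryl ether aldehyde ⇐ Cu-catalysed O-arylation of a mono-MOM catechol with 4-bromo-3,5-dimethoxybenzaldehyde.
4. Mono-protected catechol ⇐ Baeyer–Villiger oxidation of the biaryl aldehyde ⇐ Suzuki coupling with PhB(OH)2 ⇐ MOM ether of 5-bromo-o-vanillin.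
5. No ring is built: the three benzene rings are bought and joined in the order biaryl C–C bond, diaryl ether C–O bond, then the side chain.

Assumption: allyl methoxymethyl ether (9) is bought as a catalogue reagent; the Si-face sense of the (+)-α-pinene-derived Ipc reagent is taken from the known behaviour of this reagent family and should be confirmed on 14 (Mosher esters).

Target check: the SMILES gives (1R,2R), the threo (syn) aryl-glycerol; ring A carries OMe, free OH and O-aryl on adjacent carbons with phenyl para to the OH.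

## Route

Step 1
Reactants: 1 5-bromo-2-hydroxy-3-methoxybenzaldehyde
Product: 2 5-bromo-3-methoxy-2-(methoxymethoxy)benzaldehyde
Conditions: MOMCl, i-Pr2NEt, CH2Cl2, 0 °C to rt
Reagents that add atoms: chloromethyl methyl ether (MOMCl), COCCl
Why: Base-mediated O-alkylation of the phenol with MOMCl (acetal protection) masks the oxygen that ends as the free phenol, so that only the oxygen created later can be arylated; no stereocentre.

Step 2
Reactants: 2 5-bromo-3-methoxy-2-(methoxymethoxy)benzaldehyde; 3 phenylboronic acid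
Product: 4 3-methoxy-2-(methoxymethoxy)-5-phenylbenzaldehyde
Conditions: Pd(dppf)Cl2 (3 mol %), K2CO3, dioxane–H2O 4:1, 85 °C
Reagents that add atoms: none
Why: Suzuki–Miyaura cross-coupling of an unhindered aryl bromide with phenylboronic acid, which tolerates the aldehyde and the MOM acetal under aqueous carbonate.

Step 3
Reactants: 4 3-methoxy-2-(methoxymethoxy)-5-phenylbenzaldehyde
Product: 6 3-methoxy-2-(methoxymethoxy)-5-phenylphenol, via aryl formate 5 (not isolated)
Conditions: mCPBA, CH2Cl2, 0 °C to rt; aq NaHCO3 wash; then K2CO3 (cat.), MeOH, rt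
Reagents that add atoms: 3-chloroperoxybenzoic acid (mCPBA), OOC(=O)c1cccc(Cl)c1
Why: Baeyer–Villiger (Dakin-type) oxidation in which the electron-rich 2,3-dioxygenated aryl group migrates in the Criegee intermediate to give formate 5, cleaved by mild methanolysis that leaves the MOM acetal intact.

Step 4
Reactants: 6 3-methoxy-2-(methoxymethoxy)-5-phenylphenol; 7 4-bromo-3,5-dimethoxybenzaldehyde
Product: 8 3,5-dimethoxy-4-[3-methoxy-2-(methoxymethoxy)-5-phenylphenoxy]benzaldehyde
Conditions: CuI (10 mol %), picolinic acid (20 mol %), K3PO4, DMSO, 90 °C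
Reagents that add atoms: none
Why: Ullmann-type Cu(I)/picolinate C–O coupling, a ligand system made for ortho-substituted partners, with a bromide activated by its para-formyl group and a phenol that has only one free OH, so the ether forms at the required oxygen.

Step 5
Reactants: 8 3,5-dimethoxy-4-[3-methoxy-2-(methoxymethoxy)-5-phenylphenoxy]benzaldehyde; 9 allyl methoxymethyl ether
Product: 14 (1R,2R)-1-{3,5-dimethoxy-4-[3-methoxy-2-(methoxymethoxy)-5-phenylphenoxy]phenyl}-2-(methoxymethoxy)but-3-en-1-ol, via allyllithium 10 (not isolated), via borate complex 11 (not isolated), via allylborane 12 (not isolated), via borinate ester 13 (not isolated)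
Conditions: 9, s-BuLi, THF, −78 °C; (−)-Ipc2BOMe, −78 °C; BF3·OEt2; then 8, −78 °C, 4 h; NaOH, H2O2, rt
Reagents that add atoms: (−)-B-methoxydiisopinocampheylborane [(−)-Ipc2BOMe, from (+)-α-pinene], COB([C@@H]1C[C@@H]2C[C@H]([C@H]1C)C2(C)C)[C@@H]1C[C@@H]2C[C@H]([C@H]1C)C2(C)C (its atoms are carried only in 11–13 and are gone in 14)
Why: Brown asymmetric γ-alkoxyallylboration: the metalated allyl ether is an α-alkoxy carbanion (d1, reversed-polarity) equivalent, so its oxygen-bearing carbon, normally an electrophilic site, bonds to the electrophilic formyl carbon through a closed six-membered chair transition state, in which the Z-enol ether geometry gives the syn (threo) relationship and the (+)-α-pinene-derived Ipc groups direct attack to the Si face of the aldehyde, setting C1 (R) and C2 (R) together (typically ≥95:5 dr, about 90% ee).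

Step 6
Reactants: 14 (1R,2R)-1-{3,5-dimethoxy-4-[3-methoxy-2-(methoxymethoxy)-5-phenylphenoxy]phenyl}-2-(methoxymethoxy)but-3-en-1-ol
Product: 17 (1R,2R)-1-{3,5-dimethoxy-4-[3-methoxy-2-(methoxymethoxy)-5-phenylphenoxy]phenyl}-2-(methoxymethoxy)propane-1,3-diol, via 3,4-diol 15 (not isolated), via aldehyde 16 (not isolated)
Conditions: OsO4 (2 mol %), NaIO4, 2,6-lutidine, dioxane–H2O 3:1, rt; extractive work-up; then NaBH4, MeOH, 0 °C
Reagents that add atoms: osmium tetroxide, O=[Os](=O)(=O)=O (catalytic, delivers the oxygen that becomes the C3 hydroxyl); sodium periodate, [Na+].[O-]I(=O)(=O)=O (stoichiometric oxygen source that re-oxidises Os)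
Why: Lemieux–Johnson cleavage (Os-catalysed dihydroxylation, periodate glycol cleavage; lutidine-buffered) followed at once by borohydride reduction converts vinyl to CH2OH without epimerising the α-alkoxy aldehyde 16, the MOM-masked phenol being inert to periodate; C1 and C2 are untouched.

Step 7
Reactants: 17 (1R,2R)-1-{3,5-dimethoxy-4-[3-methoxy-2-(methoxymethoxy)-5-phenylphenoxy]phenyl}-2-(methoxymethoxy)propane-1,3-diol
Product: 18 (1R,2R)-1-[4-(2-hydroxy-3-methoxy-5-phenylphenoxy)-3,5-dimethoxyphenyl]propane-1,2,3-triol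
Conditions: 2 M aq HCl–THF 1:1, 40 °C
Reagents that add atoms: none
Why: Acid-catalysed acetal hydrolysis removes the aryl and the secondary alkyl MOM groups in aqueous THF, where water is the only nucleophile (no benzylic methyl ether can form) and no bond at C1 or C2 is broken, so the (1R,2R) configuration is retained.

## Compound list

1 | 5-bromo-2-hydroxy-3-methoxybenzaldehyde (5-bromo-o-vanillin) | COc1cc(Br)cc(C=O)c1O | starting material
2 | 5-bromo-3-methoxy-2-(methoxymethoxy)benzaldehyde | COCOc1c(OC)cc(Br)cc1C=O | intermediate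
3 | phenylboronic acid | OB(O)c1ccccc1 | starting material
4 | 3-methoxy-2-(methoxymethoxy)-5-phenylbenzaldehyde | COCOc1c(OC)cc(-c2ccccc2)cc1C=O | intermediate
5 | 3-methoxy-2-(methoxymethoxy)-5-phenylphenyl formate | COCOc1c(OC)cc(-c2ccccc2)cc1OC=O | intermediate (not isolated)
6 | 3-methoxy-2-(methoxymethoxy)-5-phenylphenol | COCOc1c(OC)cc(-c2ccccc2)cc1O | intermediate
7 | 4-bromo-3,5-dimethoxybenzaldehyde | COc1cc(C=O)cc(OC)c1Br | starting material
8 | 3,5-dimethoxy-4-[3-methoxy-2-(methoxymethoxy)-5-phenylphenoxy]benzaldehyde | COc1cc(-c2ccccc2)cc(Oc2c(OC)cc(C=O)cc2OC)c1OCOC | intermediate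
9 | allyl methoxymethyl ether, 3-(methoxymethoxy)prop-1-ene | C=CCOCOC | starting material
10 | (Z)-3-(methoxymethoxy)allyllithium (metalated 9) | [Li]C/C=C\OCOC | intermediate (not isolated)
11 | lithium [(Z)-3-(methoxymethoxy)allyl](methoxy)diisopinocampheylborate | [Li+].CO[B-](C/C=C\OCOC)([C@@H]1C[C@@H]2C[C@H]([C@H]1C)C2(C)C)[C@@H]1C[C@@H]2C[C@H]([C@H]1C)C2(C)C | intermediate (not isolated)
12 | [(Z)-3-(methoxymethoxy)allyl]diisopinocampheylborane, Ipc from (+)-α-pinene | COCO/C=C\CB([C@@H]1C[C@@H]2C[C@H]([C@H]1C)C2(C)C)[C@@H]1C[C@@H]2C[C@H]([C@H]1C)C2(C)C | intermediate (not isolated)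
13 | O-diisopinocampheylboryl ether (borinate) of 14 | COc1cc(-c2ccccc2)cc(Oc2c(OC)cc([C@@H](OB([C@@H]3C[C@@H]4C[C@H]([C@H]3C)C4(C)C)[C@@H]3C[C@@H]4C[C@H]([C@H]3C)C4(C)C)[C@H](OCOC)C=C)cc2OC)c1OCOC | intermediate (not isolated)
14 | (1R,2R)-1-{3,5-dimethoxy-4-[3-methoxy-2-(methoxymethoxy)-5-phenylphenoxy]phenyl}-2-(methoxymethoxy)but-3-en-1-ol | COc1cc(-c2ccccc2)cc(Oc2c(OC)cc([C@@H](O)[C@H](OCOC)C=C)cc2OC)c1OCOC | intermediate
15 | 1-{3,5-dimethoxy-4-[3-methoxy-2-(methoxymethoxy)-5-phenylphenoxy]phenyl}-2-(methoxymethoxy)butane-1,3,4-triol; C1 and C2 as in 14, both C3 epimers | COc1cc(-c2ccccc2)cc(Oc2c(OC)cc([C@@H](O)[C@H](OCOC)C(O)CO)cc2OC)c1OCOC | intermediate (not isolated)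
16 | (2S,3R)-3-{3,5-dimethoxy-4-[3-methoxy-2-(methoxymethoxy)-5-phenylphenoxy]phenyl}-3-hydroxy-2-(methoxymethoxy)propanal | COc1cc(-c2ccccc2)cc(Oc2c(OC)cc([C@@H](O)[C@H](OCOC)C=O)cc2OC)c1OCOC | intermediate (not isolated)
17 | (1R,2R)-1-{3,5-dimethoxy-4-[3-methoxy-2-(methoxymethoxy)-5-phenylphenoxy]phenyl}-2-(methoxymethoxy)propane-1,3-diol | COc1cc(-c2ccccc2)cc(Oc2c(OC)cc([C@@H](O)[C@H](OCOC)CO)cc2OC)c1OCOC | intermediate
18 | (1R,2R)-1-[4-(2-hydroxy-3-methoxy-5-phenylphenoxy)-3,5-dimethoxyphenyl]propane-1,2,3-triol | COc1cc(-c2ccccc2)cc(Oc2c(OC)cc([C@@H](O)[C@H](O)CO)cc2OC)c1O | target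

## Step count and risks

Total steps: 7. Longest linear sequence: 7 (1 → 18; compounds 3, 7 and 9 are bought).

The three steps most likely to fail are steps 4, 5 and 7.

The copper coupling of step 4 joins a bromide flanked by two methoxy groups to an ortho-substituted phenol and may stall or give reduced arene. The fallback sets out from phenol 6 and comes back at aldehyde 8. It drops the metal-catalysed coupling for a nucleophilic aromatic substitution: 6 and purchased 4-fluoro-3,5-dimethoxybenzaldehyde (K2CO3, DMSO, 110 °C) react by addition–elimination through a Meisenheimer complex stabilised by the para-formyl group, where the small fluoride eases the steric problem. This gives 8 directly and no new compound is made (F0).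

The allylboration of step 5 carries the whole stereochemical load; about 90% ee is typical, and the lithiation–borane sequence is operationally demanding. The enantiomeric purity can be raised by recrystallising 17 or 18, and if the sense of induction proves opposite, (+)-Ipc2BOMe is used instead. The fallback sets out from aldehyde 8 and allyl ether 9 and comes back at 14. It keeps the same d1 disconnection but moves stereocontrol from a stoichiometric chiral borane to a catalyst. Compound 9 is metalated as before (10) and trapped with 2-isopropoxy-4,4,5,5-tetramethyl-1,3,2-dioxaborolane to give the isolable, achiral pinacol (Z)-3-(methoxymethoxy)allylboronate F1. F1 is then added to 8 under chiral phosphoric acid catalysis (5 mol %, toluene, −30 °C), using the TRIP enantiomer that delivers allyl to the Si face of aryl aldehydes ((S)-TRIP by analogy with the benzaldehyde/allyl-Bpin case). This extension to a γ-alkoxy boronate is plausible but not established. It gives the O-pinacolboryl ether F2, which is hydrolysed on work-up to 14.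

The acid deprotection of step 7 can epimerise the electron-rich benzylic carbinol, or the oxocarbenium ion from the alkyl MOM group can be trapped by a neighbouring hydroxyl as a cyclic methylene acetal. The fallback sets out from 17 and comes back at 18. It first blocks both free hydroxyls: Ac2O, pyridine and catalytic DMAP give the 1,3-diacetate F3, in which no hydroxyl can capture the oxocarbenium ion and the benzylic oxygen is no longer a protonatable alcohol. Both MOM groups are then removed by soft Lewis acid–thiol transfer (ZnBr2, n-PrSH, CH2Cl2, 0 °C, minutes) to give the diacetate diol F4, and methanolysis (K2CO3, MeOH, rt) gives 18.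

Further compounds
F0 | step 4 | none | none
F1 | step 5 | 2-[(2Z)-3-(methoxymethoxy)prop-2-en-1-yl]-4,4,5,5-tetramethyl-1,3,2-dioxaborolane | COCO/C=C\CB1OC(C)(C)C(C)(C)O1
F2 | step 5 | O-pinacolboryl ether of 14 | COc1cc(-c2ccccc2)cc(Oc2c(OC)cc([C@@H](OB3OC(C)(C)C(C)(C)O3)[C@H](OCOC)C=C)cc2OC)c1OCOC
F3 | step 7 | (1R,2R)-1-{3,5-dimethoxy-4-[3-methoxy-2-(methoxymethoxy)-5-phenylphenoxy]phenyl}-2-(methoxymethoxy)propane-1,3-diyl diacetate | COc1cc(-c2ccccc2)cc(Oc2c(OC)cc([C@@H](OC(C)=O)[C@H](OCOC)COC(C)=O)cc2OC)c1OCOC
F4 | step 7 | (1R,2R)-2-hydroxy-1-[4-(2-hydroxy-3-methoxy-5-phenylphenoxy)-3,5-dimethoxyphenyl]propane-1,3-diyl diacetate | COc1cc(-c2ccccc2)cc(Oc2c(OC)cc([C@@H](OC(C)=O)[C@H](O)COC(C)=O)cc2OC)c1O
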